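**Retrosynthetic overview**

1. Hypoxyterpoid A (24) comes from diester 22 by thiolate demethylation. Diester 22 comes from the acyclic aldehyde 20 in one Lewis-acid cascade that closes ring A first (C1–C2, Prins addition of the C2 aldehyde to the isopropenyl group on C5) and ring B second (C9–C10, capture of the C10 cation by the C8=C9 allylsilane, which also delivers the C8=C17 methylene).
2. Enabling feature: in ring A the C2 carbinol is 1,3 to the quaternary C10 across the C1 methylene, and in ring B C10 is homoallylic to the exocyclic C8=C17 alkene through C9. The C1=C10 double bond of an isopropenyl group on C5 is therefore a two-ended linchpin (C1 to C2, C10 to C9).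
3. Aldehyde 20 comes from gem-dibromide 16 (C9–C16 from methyl geranate by ozonolysis, C8 from CBr4) by two stereoretentive Negishi couplings: first the C7 alkylzinc 17 trans to C11, then Me3SiCH2ZnCl cis to C11.
4. The C4/C5 stereodiad comes from δ-lactone 9: rhodium-catalysed asymmetric 1,4-addition of an isopropenyl group to 5,6-dihydro-2H-pyran-2-one sets C5, two enolate alkylations anti to the isopropenyl group set C4, and selenolate opens the lactone at O–C7.

Key step: step 12

Remark: carbon labels C1–C20 are the labdane positions of the target and are used for the same carbons in all intermediates; (S)-BINAP is assumed to show the same sense of induction with the lactone as with cyclic enones, and methyl geranate is used as the pure 2E isomer.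

**Step 1**
Reactants: 1 5,6-dihydro-2H-pyran-2-one; 2 potassium trifluoro(prop-1-en-2-yl)borate
Product: 3 (4S)-4-(prop-1-en-2-yl)oxan-2-one
Conditions: [Rh(cod)2]PF6 (3 mol %), (S)-BINAP (3.3 mol %), toluene/H2O, 100 °C
Reagents that add atoms: none
Why: Hayashi–Miyaura-type rhodium-catalysed asymmetric 1,4-addition of an alkenylboron reagent to an α,β-unsaturated lactone, in which the BINAP–rhodium alkenyl complex should add to one enantioface of the enoate and so set C5 (4S in the lactone).

**Step 2**
Reactants: 4 2-iodoethanol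
Product: 5 (2-iodoethoxy)triethylsilane
Conditions: Et3SiCl, imidazole, CH2Cl2, 0 °C
Reagents that add atoms: chlorotriethylsilane, CC[Si](Cl)(CC)CC
Why: Imidazole-mediated silylation of a primary alcohol should give the two-carbon electrophile as a base-stable silyl ether that step 11 can oxidise directly.

**Step 3**
Reactants: 3 (4S)-4-(prop-1-en-2-yl)oxan-2-one; 5 (2-iodoethoxy)triethylsilane
Product: 7 (3R,4S)-4-(prop-1-en-2-yl)-3-[2-(triethylsilyloxy)ethyl]oxan-2-one, via lithium lactone enolate 6 (not isolated)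
Conditions: LiN(iPr)2, THF, −78 °C; then 5, DMPU, −78 to −30 °C
Reagents that add atoms: none
Why: Enolate alkylation of the lactone (only one enolisable position) with a primary iodide should place the arm anti to the isopropenyl group, although this centre is made planar again in step 4.

**Step 4**
Reactants: 7 (3R,4S)-4-(prop-1-en-2-yl)-3-[2-(triethylsilyloxy)ethyl]oxan-2-one
Product: 9 (3S,4R)-3-methyl-4-(prop-1-en-2-yl)-3-[2-(triethylsilyloxy)ethyl]oxan-2-one, via lithium lactone enolate 8 (not isolated)
Conditions: LiN(iPr)2, THF, −78 °C; then MeI, −78 to −40 °C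
Reagents that add atoms: iodomethane, CI
Why: Second enolate alkylation, in which the tetrasubstituted enolate should be methylated on the face anti to the adjacent pseudo-axial isopropenyl group (1,2-induction reinforced by allylic strain), setting the C4 quaternary centre with the methyl trans and the two-carbon arm cis to the isopropenyl group.

**Step 5**
Reactants: 9 (3S,4R)-3-methyl-4-(prop-1-en-2-yl)-3-[2-(triethylsilyloxy)ethyl]oxan-2-one
Product: 11 methyl (2S,3R)-2,4-dimethyl-3-[2-(phenylselanyl)ethyl]-2-[2-(triethylsilyloxy)ethyl]pent-4-enoate, via sodium selanyl carboxylate 10 (not isolated)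
Conditions: (PhSe)2, NaH, THF, 65 °C; then 9, HMPA, 65 °C; then MeI, 25 °C
Reagents that add atoms: diphenyl diselenide, c1ccccc1[Se][Se]c1ccccc1; iodomethane, CI
Why: SN2 ring opening of the lactone at the O–CH2 carbon (C7) by the soft selenolate (alkyl–oxygen cleavage) followed by O-methylation of the carboxylate should give the open-chain ester without touching a stereocentre.

**Step 6**
Reactants: 11 methyl (2S,3R)-2,4-dimethyl-3-[2-(phenylselanyl)ethyl]-2-[2-(triethylsilyloxy)ethyl]pent-4-enoate
Product: 12 methyl (2S,3R)-3-(2-iodoethyl)-2,4-dimethyl-2-[2-(triethylsilyloxy)ethyl]pent-4-enoate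
Conditions: MeI (excess), NaI, DMF, 60–80 °C
Reagents that add atoms: iodomethane, CI
Why: Selenide-to-iodide exchange, in which Se-methylation gives a selenonium salt and iodide displaces methyl phenyl selenide from the primary C7 carbon by SN2.

**Step 7**
Reactants: 13 methyl (2E)-3,7-dimethylocta-2,6-dienoate (methyl geranate)
Product: 15 methyl (2E)-3-methyl-6-oxohex-2-enoate, via ozonide 14 (not isolated)
Conditions: O3 (1 equiv), CH2Cl2, −78 °C; then Me2S, −78 to 25 °C
Reagents that add atoms: ozone, [O-][O+]=O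
Why: Chemoselective ozonolysis should cleave only the electron-rich trisubstituted 6,7-alkene and leave the ester-conjugated alkene, so the 2E geometry (C13=C14 of the target) is carried through.

**Step 8**
Reactants: 15 methyl (2E)-3-methyl-6-oxohex-2-enoate
Product: 16 methyl (2E)-7,7-dibromo-3-methylhepta-2,6-dienoate
Conditions: CBr4, PPh3, Zn, CH2Cl2, 25 °C; then 15, 0 to 25 °C
Reagents that add atoms: tetrabromomethane, BrC(Br)(Br)Br
Why: Corey–Fuchs (Ramirez) dibromo-olefination of the aldehyde with the ylide made from PPh3, CBr4 and Zn should add C8 as a gem-dibromoalkene.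

**Step 9**
Reactants: 12 methyl (2S,3R)-3-(2-iodoethyl)-2,4-dimethyl-2-[2-(triethylsilyloxy)ethyl]pent-4-enoate; 16 methyl (2E)-7,7-dibromo-3-methylhepta-2,6-dienoate
Product: 18 dimethyl (2E,6Z,10R,11S)-7-bromo-3,11-dimethyl-10-(prop-1-en-2-yl)-11-[2-(triethylsilyloxy)ethyl]dodeca-2,6-dienedioate, via alkylzinc iodide 17 (not isolated)
Conditions: Zn, LiCl, THF, 40 °C; then 16, PdCl2(DPEphos) (5 mol %), THF/DMF, 23 °C
Reagents that add atoms: none
Why: LiCl-assisted zinc insertion and Negishi coupling, in which oxidative addition should occur selectively at the less hindered C–Br bond trans to the chain of the 1,1-dibromoalkene, so C7 is placed trans to C11 and the Z-bromide is left.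

**Step 10**
Reactants: 18 dimethyl (2E,6Z,10R,11S)-7-bromo-3,11-dimethyl-10-(prop-1-en-2-yl)-11-[2-(triethylsilyloxy)ethyl]dodeca-2,6-dienedioate
Product: 19 dimethyl (2E,6Z,10R,11S)-3,11-dimethyl-10-(prop-1-en-2-yl)-11-[2-(triethylsilyloxy)ethyl]-7-[(trimethylsilyl)methyl]dodeca-2,6-dienedioate
Conditions: Me3SiCH2MgCl, ZnCl2, THF, 0 °C; then 18, Pd(t-Bu3P)2 (3 mol %), THF, 23 °C
Reagents that add atoms: (trimethylsilyl)methylmagnesium chloride, C[Si](C)(C)C[Mg]Cl
Why: Second Negishi coupling of the alkenyl bromide should proceed with retention and place the silylmethyl group cis to C11, giving the 6Z allylsilane.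

**Step 11**
Reactants: 19 dimethyl (2E,6Z,10R,11S)-3,11-dimethyl-10-(prop-1-en-2-yl)-11-[2-(triethylsilyloxy)ethyl]-7-[(trimethylsilyl)methyl]dodeca-2,6-dienedioate
Product: 20 dimethyl (2E,6Z,10R,11S)-3,11-dimethyl-11-(2-oxoethyl)-10-(prop-1-en-2-yl)-7-[(trimethylsilyl)methyl]dodeca-2,6-dienedioate
Conditions: (COCl)2, DMSO, CH2Cl2, −78 to −30 °C; then Et3N, −78 to 0 °C
Reagents that add atoms: none
Why: Swern oxidation applied directly to a primary triethylsilyl ether, in which the ether oxygen attacks the chlorodimethylsulfonium ion with loss of the silyl group, should give the aldehyde without passing through a free γ-hydroxy ester that would lactonise onto C19.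

**Step 12**
Reactants: 20 dimethyl (2E,6Z,10R,11S)-3,11-dimethyl-11-(2-oxoethyl)-10-(prop-1-en-2-yl)-7-[(trimethylsilyl)methyl]dodeca-2,6-dienedioate
Product: 22 dimethyl 2α-hydroxylabda-8(17),13E-diene-15,19-dioate, via aluminium alkoxide 21 (not isolated)
Conditions: MeAlCl2 (3 equiv), CH2Cl2, −78 °C; then aq. NaHCO3
Reagents that add atoms: none
Why: MeAlCl2 activates the C2 aldehyde, C1 of the isopropenyl group on C5 adds to it (Prins addition) and the tertiary C10 cation so formed is captured by C9 of the allylsilane with loss of the silyl group, which places the alkene at C8=C17. The closest known reaction types are the alkylaluminium-halide-promoted Prins cyclisation of 5-methylhex-5-enals and the acetal-initiated cation–olefin polycyclisation terminated by an allylsilane (Hosomi–Sakurai-type termination). Ring A closes in a six-membered mode that is endo to the C1=C10 alkene and exo to the C2=O group, and ring B closes 6-endo onto the C8=C9 alkene, both through one chair–chair array in which C2 and C9 add anti across C1=C10. C10 is controlled by the resident C5 centre (the C5–C6 tether stays equatorial on the forming ring A, so the ring fusion is trans and the C10 methyl axial), C9 by the 6Z geometry of the allylsilane (C11 is cis to the silylmethyl group and ends equatorial), and C2 by the equatorial position of the aluminium-bound oxygen, which avoids the 1,3-diaxial contact with the axial C4 ester. The step needs capture of the C10 cation by C9 to outrun proton loss from C20 (carbonyl-ene channel), trapping by the C19 ester oxygen and direct aldehyde–allylsilane addition, and this is secured by the six-membered chair access of the strongly π-nucleophilic allylsilane, the strained five- and eight-membered alternatives, and the proton-scavenging Lewis acid that keeps the allylsilane intact.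

**Step 13**
Reactants: 22 dimethyl 2α-hydroxylabda-8(17),13E-diene-15,19-dioate
Product: 24 hypoxyterpoid A (2α-hydroxylabda-8(17),13E-diene-15,19-dioic acid), via dilithium dicarboxylate 23 (not isolated)
Conditions: n-PrSLi (excess), HMPA, 25 °C; then aq. HCl to pH 3
Reagents that add atoms: none
Why: SN2 demethylation of both methyl esters by thiolate does not depend on access to the hindered axial C19 carbonyl and should leave the exocyclic alkene, the enoate geometry and the C2 hydroxyl untouched.

**Compound list**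

1 | 5,6-dihydro-2H-pyran-2-one | O=C1C=CCCO1 | starting material
2 | potassium trifluoro(prop-1-en-2-yl)borate | [K+].C=C(C)[B-](F)(F)F | starting material
3 | (4S)-4-(prop-1-en-2-yl)oxan-2-one | C=C(C)[C@H]1CCOC(=O)C1 | intermediate
4 | 2-iodoethanol | OCCI | starting material
5 | (2-iodoethoxy)triethylsilane | CC[Si](CC)(CC)OCCI | intermediate
6 | lithium enolate of 3 | C=C(C)[C@H]1CCOC(O[Li])=C1 | intermediate
7 | (3R,4S)-4-(prop-1-en-2-yl)-3-[2-(triethylsilyloxy)ethyl]oxan-2-one (3,4-trans) | C=C(C)[C@H]1CCOC(=O)[C@@H]1CCO[Si](CC)(CC)CC | intermediate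
8 | lithium enolate of 7 | C=C(C)[C@H]1CCOC(O[Li])=C1CCO[Si](CC)(CC)CC | intermediate
9 | (3S,4R)-3-methyl-4-(prop-1-en-2-yl)-3-[2-(triethylsilyloxy)ethyl]oxan-2-one (methyl trans to isopropenyl; the C4 descriptor changes by priority only) | C=C(C)[C@H]1CCOC(=O)[C@@]1(C)CCO[Si](CC)(CC)CC | intermediate
10 | sodium (2S,3R)-2,4-dimethyl-3-[2-(phenylselanyl)ethyl]-2-[2-(triethylsilyloxy)ethyl]pent-4-enoate | [Na+].[O-]C(=O)[C@@](C)(CCO[Si](CC)(CC)CC)[C@H](CC[Se]c1ccccc1)C(C)=C | intermediate
11 | methyl (2S,3R)-2,4-dimethyl-3-[2-(phenylselanyl)ethyl]-2-[2-(triethylsilyloxy)ethyl]pent-4-enoate | COC(=O)[C@@](C)(CCO[Si](CC)(CC)CC)[C@H](CC[Se]c1ccccc1)C(C)=C | intermediate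
12 | methyl (2S,3R)-3-(2-iodoethyl)-2,4-dimethyl-2-[2-(triethylsilyloxy)ethyl]pent-4-enoate | COC(=O)[C@@](C)(CCO[Si](CC)(CC)CC)[C@H](CCI)C(C)=C | intermediate
13 | methyl (2E)-3,7-dimethylocta-2,6-dienoate (methyl geranate) | COC(=O)/C=C(\C)CCC=C(C)C | starting material
14 | methyl (2E)-5-(5,5-dimethyl-1,2,4-trioxolan-3-yl)-3-methylpent-2-enoate (ozonide) | COC(=O)/C=C(\C)CCC1OOC(C)(C)O1 | intermediate
15 | methyl (2E)-3-methyl-6-oxohex-2-enoate | COC(=O)/C=C(\C)CCC=O | intermediate
16 | methyl (2E)-7,7-dibromo-3-methylhepta-2,6-dienoate | COC(=O)/C=C(\C)CCC=C(Br)Br | intermediate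
17 | alkylzinc iodide from 12 (C7–ZnI) | COC(=O)[C@@](C)(CCO[Si](CC)(CC)CC)[C@H](CC[Zn]I)C(C)=C | intermediate
18 | dimethyl (2E,6Z,10R,11S)-7-bromo-3,11-dimethyl-10-(prop-1-en-2-yl)-11-[2-(triethylsilyloxy)ethyl]dodeca-2,6-dienedioate | COC(=O)/C=C(\C)CC/C=C(\Br)CC[C@H](C(C)=C)[C@](C)(CCO[Si](CC)(CC)CC)C(=O)OC | intermediate
19 | dimethyl (2E,6Z,10R,11S)-3,11-dimethyl-10-(prop-1-en-2-yl)-11-[2-(triethylsilyloxy)ethyl]-7-[(trimethylsilyl)methyl]dodeca-2,6-dienedioate | COC(=O)/C=C(\C)CC/C=C(\C[Si](C)(C)C)CC[C@H](C(C)=C)[C@](C)(CCO[Si](CC)(CC)CC)C(=O)OC | intermediate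
20 | dimethyl (2E,6Z,10R,11S)-3,11-dimethyl-11-(2-oxoethyl)-10-(prop-1-en-2-yl)-7-[(trimethylsilyl)methyl]dodeca-2,6-dienedioate | COC(=O)/C=C(\C)CC/C=C(\C[Si](C)(C)C)CC[C@H](C(C)=C)[C@](C)(CC=O)C(=O)OC | intermediate
21 | chloro(methyl)aluminium 2α-alkoxide of 22 | C=C1CC[C@@H]2[C@](C)(C[C@@H](O[Al](C)Cl)C[C@]2(C)C(=O)OC)[C@H]1CC/C(C)=C/C(=O)OC | intermediate
22 | dimethyl 2α-hydroxylabda-8(17),13E-diene-15,19-dioate | C=C1CC[C@@H]2[C@](C)(C[C@@H](O)C[C@]2(C)C(=O)OC)[C@H]1CC/C(C)=C/C(=O)OC | intermediate
23 | dilithium 2α-hydroxylabda-8(17),13E-diene-15,19-dioate | [Li+].[Li+].C=C1CC[C@@H]2[C@](C)(C[C@@H](O)C[C@]2(C)C([O-])=O)[C@H]1CC/C(C)=C/C([O-])=O | intermediate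
24 | hypoxyterpoid A (2α-hydroxylabda-8(17),13E-diene-15,19-dioic acid) | C=C1CC[C@@H]2[C@](C)(C[C@@H](O)C[C@]2(C)C(=O)O)[C@H]1CC/C(C)=C/C(=O)O | target

**Step count and risks**

Total step count: 13. Longest linear sequence: 10 steps (1, 3, 4, 5, 6, 9, 10, 11, 12, 13).

Step 12. What may go wrong: the cascade may end after ring A, either by proton transfer from C20 to the aluminium-bound oxygen or by trapping of the C10 cation by the C19 ester oxygen, and an axial aldehyde complex may erode the equatorial preference at C2. The fallback sets out from 20 and comes back at 22. The aldehyde is converted with propane-1,3-diol and PPTS into the 1,3-dioxane acetal F1. TiCl4 in CH2Cl2 at −78 °C then triggers the acetal-initiated cation–olefin bicyclisation with allylsilane termination, a channel in which the oxygen stays alkylated and cannot take up the C20 proton, and should give the 2α-(3-hydroxypropoxy) diester F2. Oxidation with DMP gives the 2α-(3-oxopropoxy) diester F3, and base-induced β-elimination (DBU, CH2Cl2) releases 22.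

Step 11. What may go wrong: the chlorodimethylsulfonium electrophile may attack the electron-rich allylsilane (chlorination or protodesilylation), and silyl transfer from the ether may be incomplete. The fallback sets out from 18 and comes back at 20. The same oxidative desilylation is run on 18, before the allylsilane exists, to give the bromo aldehyde F4. HC(OMe)3, PPTS and MeOH give the bromo dimethyl acetal F5. Negishi coupling with Me3SiCH2ZnCl as in step 10 gives the acetal allylsilane F6, and PPTS in wet acetone releases 20.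

Step 5 (together with step 6). What may go wrong: reversible acyl attack may compete with slow alkyl–oxygen cleavage at the congested lactone, and selenonium formation in the following exchange may be sluggish. The fallback sets out from 9 and comes back at 12. LiAlH4 in THF reduces the lactone to the diol F7. I2, PPh3 and imidazole iodinate only the unhindered C7 hydroxyl (the neopentyl C19 hydroxyl is left) to give the iodo alcohol F8. DMP gives the iodo aldehyde F9; NaClO2, NaH2PO4 and 2-methylbut-2-ene give the iodo acid F10; Me3SiCHN2 in MeOH/toluene gives 12.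

**Further compounds**

F1 | step 12 | dimethyl (2E,6Z,10R,11S)-11-(1,3-dioxan-2-ylmethyl)-3,11-dimethyl-10-(prop-1-en-2-yl)-7-[(trimethylsilyl)methyl]dodeca-2,6-dienedioate | COC(=O)/C=C(\C)CC/C=C(\C[Si](C)(C)C)CC[C@H](C(C)=C)[C@](C)(CC1OCCCO1)C(=O)OC
F2 | step 12 | dimethyl 2α-(3-hydroxypropoxy)labda-8(17),13E-diene-15,19-dioate | C=C1CC[C@@H]2[C@](C)(C[C@@H](OCCCO)C[C@]2(C)C(=O)OC)[C@H]1CC/C(C)=C/C(=O)OC
F3 | step 12 | dimethyl 2α-(3-oxopropoxy)labda-8(17),13E-diene-15,19-dioate | C=C1CC[C@@H]2[C@](C)(C[C@@H](OCCC=O)C[C@]2(C)C(=O)OC)[C@H]1CC/C(C)=C/C(=O)OC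
F4 | step 11 | dimethyl (2E,6Z,10R,11S)-7-bromo-3,11-dimethyl-11-(2-oxoethyl)-10-(prop-1-en-2-yl)dodeca-2,6-dienedioate | COC(=O)/C=C(\C)CC/C=C(\Br)CC[C@H](C(C)=C)[C@](C)(CC=O)C(=O)OC
F5 | step 11 | dimethyl (2E,6Z,10R,11S)-7-bromo-11-(2,2-dimethoxyethyl)-3,11-dimethyl-10-(prop-1-en-2-yl)dodeca-2,6-dienedioate | COC(=O)/C=C(\C)CC/C=C(\Br)CC[C@H](C(C)=C)[C@](C)(CC(OC)OC)C(=O)OC
F6 | step 11 | dimethyl (2E,6Z,10R,11S)-11-(2,2-dimethoxyethyl)-3,11-dimethyl-10-(prop-1-en-2-yl)-7-[(trimethylsilyl)methyl]dodeca-2,6-dienedioate | COC(=O)/C=C(\C)CC/C=C(\C[Si](C)(C)C)CC[C@H](C(C)=C)[C@](C)(CC(OC)OC)C(=O)OC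
F7 | step 5 | (2S,3R)-2-methyl-3-(prop-1-en-2-yl)-2-[2-(triethylsilyloxy)ethyl]pentane-1,5-diol | OC[C@@](C)(CCO[Si](CC)(CC)CC)[C@H](CCO)C(C)=C
F8 | step 5 | (2S,3R)-5-iodo-2-methyl-3-(prop-1-en-2-yl)-2-[2-(triethylsilyloxy)ethyl]pentan-1-ol | OC[C@@](C)(CCO[Si](CC)(CC)CC)[C@H](CCI)C(C)=C
F9 | step 5 | (2S,3R)-5-iodo-2-methyl-3-(prop-1-en-2-yl)-2-[2-(triethylsilyloxy)ethyl]pentanal | O=C[C@@](C)(CCO[Si](CC)(CC)CC)[C@H](CCI)C(C)=C
F10 | step 5 | (2S,3R)-5-iodo-2-methyl-3-(prop-1-en-2-yl)-2-[2-(triethylsilyloxy)ethyl]pentanoic acid | OC(=O)[C@@](C)(CCO[Si](CC)(CC)CC)[C@H](CCI)C(C)=C
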